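**Retrosynthetic overview** (locants C1–C4 are those of the target; ring A = fused dimethoxybenzene, ring B = saturated carbocycle, ring C = pendant aryl)
1. 13 ⇐ O-methylation of alcohol 12 ⇐ hydroxyl-directed syn hydrogenation of tetrasubstituted alkene 11, which sets C1 and C2 (1,2-cis, 2,3-trans) from the C3 stereocenter.
2. 11 ⇐ key step: acid-triggered ring expansion of cyclopropyl diaryl carbinol 8 (cyclopropane → ring B; C4–C4a bond and C1=C2 alkene), intercepted in the same flask by a methoxymethyl cation (C2–CH2OMe bond).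
3. 8 ⇐ double addition of (3,4-dimethoxyphenyl)lithium to enantiopure cyclopropane-fused lactone 4; both aryl rings arrive together, and C3 with its CH2O arm comes from 4.
4. Aryllithium ⇐ 4-bromoveratrole 3 ⇐ veratrole 2 ⇐ catechol 1.
5. Ring order: rings A and C are carried in from catechol; ring B is formed last, from the cyclopropane of 4.

Assumption: enantiopure (1R,5S)-3-oxabicyclo[3.1.0]hexan-2-one (4) is taken as a purchasable building block.

**Step 1**
Reactants: 1 catechol (benzene-1,2-diol)
Product: 2 1,2-dimethoxybenzene (veratrole)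
Conditions: MeI (2.5 equiv), K2CO3 (3 equiv), acetone, reflux
Reagents that add atoms: iodomethane, CI
Why: Double Williamson ether synthesis, in which the carbonate-generated catecholate is methylated twice by SN2 attack on MeI.

**Step 2**
Reactants: 2 1,2-dimethoxybenzene
Product: 3 4-bromo-1,2-dimethoxybenzene
Conditions: NBS (1.0 equiv), MeCN, 0 °C → rt
Reagents that add atoms: N-bromosuccinimide, O=C1CCC(=O)N1Br
Why: Electrophilic aromatic bromination, which occurs once and para to a methoxy group (C4) because the ortho sites are more hindered.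

**Step 3**
Reactants: 3 4-bromo-1,2-dimethoxybenzene (2.1 equiv); 4 (1R,5S)-3-oxabicyclo[3.1.0]hexan-2-one
Product: 8 {(1R,2S)-2-[(tert-butyldiphenylsilyloxy)methyl]cyclopropyl}bis(3,4-dimethoxyphenyl)methanol, via aryllithium 5 (not isolated), via ketone alkoxide 6 (not isolated), via dilithium dialkoxide 7 (not isolated)
Conditions: n-BuLi (2.1 equiv), THF, −78 °C; add 4, −78 → 0 °C; then t-BuPh2SiCl (1.2 equiv), DMAP (10 mol%), 0 °C → rt; then H2O
Reagents that add atoms: tert-butyl(chloro)diphenylsilane, CC(C)(C)[Si](Cl)(c1ccccc1)c1ccccc1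
Why: Bromine–lithium exchange gives aryllithium 5, which adds twice to the lactone carbonyl (acyl substitution to ketone 6, then 1,2-addition) without touching the cyclopropane stereocenters, and only the unhindered primary alkoxide of 7 is silylated in situ because the tertiary diaryl alkoxide is too hindered.

**Step 4**
Reactants: 8 {(1R,2S)-2-[(tert-butyldiphenylsilyloxy)methyl]cyclopropyl}bis(3,4-dimethoxyphenyl)methanol
Product: 11 [(2S)-4-(3,4-dimethoxyphenyl)-6,7-dimethoxy-3-(methoxymethyl)-1,2-dihydronaphthalen-2-yl]methanol, via dihydronaphthalene silyl ether 9 (not isolated), via methoxymethylated silyl ether 10 (not isolated)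
Conditions: TfOH (10 mol%), 4 Å MS, CH2Cl2, −20 °C → rt; then CH2(OMe)2 (5 equiv), −40 → 0 °C; Et3N; then Bu4NF (1.5 equiv), THF, rt
Reagents that add atoms: dimethoxymethane, COCOC
Why: Proposed new method: TfOH ionises the diaryl carbinol of 8 to a bis(3,4-dimethoxyphenyl)-stabilised cyclopropylcarbinyl cation, the ring is opened at its unsubstituted CH2 (the other ring carbon carries the bulky, inductively withdrawing CH2OSi group) by the ortho carbon para to a methoxy group of one aryl ring, so that the three cyclopropane carbons, the carbinol carbon and two arene carbons become ring B of 9 while the stereocenter from 4 is never touched; the methoxymethyl cation from CH2(OMe)2 then adds to the only nucleophilic alkene carbon (C3) of this 1,1-diarylalkene, the diarylcarbenium ion re-formed at C4 can lose only the C3 proton and gives tetrasubstituted alkene 10 (Prins-type vinylic substitution), and fluoride frees the primary alcohol; the closest known reaction types are the acid-mediated ring enlargement of cyclopropyl diaryl carbinols to 1-aryl-3,4-dihydronaphthalenes (cyclopropylcarbinyl–homoallyl rearrangement with Friedel–Crafts closure) and the Lewis-acid addition of acetal-derived oxocarbenium ions to 1,1-diarylethylenes, neither shown on a ring-substituted cyclopropane nor coupled in one flask.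

**Step 5**
Reactants: 11 [(2S)-4-(3,4-dimethoxyphenyl)-6,7-dimethoxy-3-(methoxymethyl)-1,2-dihydronaphthalen-2-yl]methanol
Product: 12 [(2S,3S,4S)-4-(3,4-dimethoxyphenyl)-6,7-dimethoxy-3-(methoxymethyl)-1,2,3,4-tetrahydronaphthalen-2-yl]methanol
Conditions: [Ir(cod)(PCy3)(py)]PF6 (5 mol%), H2 (50 bar), CH2Cl2, rt
Reagents that add atoms: none
Why: Hydroxyl-directed homogeneous hydrogenation, in which the homoallylic CH2OH (held pseudoaxial by allylic 1,2-strain) binds the cationic iridium dihydride far better than the methyl ether, so both hydrogens are delivered to the alkene face it occupies and one syn addition sets C3 (CH2OMe trans to CH2OH) and C4 (aryl cis to CH2OMe) of 12.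

**Step 6**
Reactants: 12 [(2S,3S,4S)-4-(3,4-dimethoxyphenyl)-6,7-dimethoxy-3-(methoxymethyl)-1,2,3,4-tetrahydronaphthalen-2-yl]methanol
Product: 13 (1S,2S,3S)-1-(3,4-dimethoxyphenyl)-6,7-dimethoxy-2,3-bis(methoxymethyl)-1,2,3,4-tetrahydronaphthalene
Conditions: NaH (1.5 equiv), MeI (2 equiv), THF, 0 °C → rt
Reagents that add atoms: iodomethane, CI
Why: Williamson ether synthesis on the single primary alcohol, under basic conditions that touch none of the three stereocenters.

**Compound list**
1 | catechol (benzene-1,2-diol) | Oc1ccccc1O | starting material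
2 | 1,2-dimethoxybenzene (veratrole) | COc1ccccc1OC | intermediate
3 | 4-bromo-1,2-dimethoxybenzene | COc1ccc(Br)cc1OC | intermediate
4 | (1R,5S)-3-oxabicyclo[3.1.0]hexan-2-one | O=C1OC[C@H]2C[C@@H]12 | starting material
5 | (3,4-dimethoxyphenyl)lithium | [Li]c1ccc(OC)c(OC)c1 | intermediate
6 | lithium alkoxide of (3,4-dimethoxyphenyl)[(1R,2S)-2-(hydroxymethyl)cyclopropyl]methanone | [Li]OC[C@H]1C[C@H]1C(=O)c1ccc(OC)c(OC)c1 | intermediate
7 | dilithium dialkoxide of [(1R,2S)-2-(hydroxymethyl)cyclopropyl]bis(3,4-dimethoxyphenyl)methanol | [Li]OC[C@H]1C[C@H]1C(O[Li])(c1ccc(OC)c(OC)c1)c1ccc(OC)c(OC)c1 | intermediate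
8 | {(1R,2S)-2-[(tert-butyldiphenylsilyloxy)methyl]cyclopropyl}bis(3,4-dimethoxyphenyl)methanol | CC(C)(C)[Si](c1ccccc1)(c1ccccc1)OC[C@H]1C[C@H]1C(O)(c1ccc(OC)c(OC)c1)c1ccc(OC)c(OC)c1 | intermediate
9 | tert-butyl{[(2S)-4-(3,4-dimethoxyphenyl)-6,7-dimethoxy-1,2-dihydronaphthalen-2-yl]methoxy}diphenylsilane | CC(C)(C)[Si](c1ccccc1)(c1ccccc1)OC[C@H]1Cc2cc(OC)c(OC)cc2C(c2ccc(OC)c(OC)c2)=C1 | intermediate
10 | tert-butyl{[(2S)-4-(3,4-dimethoxyphenyl)-6,7-dimethoxy-3-(methoxymethyl)-1,2-dihydronaphthalen-2-yl]methoxy}diphenylsilane | CC(C)(C)[Si](c1ccccc1)(c1ccccc1)OC[C@H]1Cc2cc(OC)c(OC)cc2C(c2ccc(OC)c(OC)c2)=C1COC | intermediate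
11 | [(2S)-4-(3,4-dimethoxyphenyl)-6,7-dimethoxy-3-(methoxymethyl)-1,2-dihydronaphthalen-2-yl]methanol | OC[C@H]1Cc2cc(OC)c(OC)cc2C(c2ccc(OC)c(OC)c2)=C1COC | intermediate
12 | [(2S,3S,4S)-4-(3,4-dimethoxyphenyl)-6,7-dimethoxy-3-(methoxymethyl)-1,2,3,4-tetrahydronaphthalen-2-yl]methanol | OC[C@H]1Cc2cc(OC)c(OC)cc2[C@H](c2ccc(OC)c(OC)c2)[C@@H]1COC | intermediate
13 | (1S,2S,3S)-1-(3,4-dimethoxyphenyl)-6,7-dimethoxy-2,3-bis(methoxymethyl)-1,2,3,4-tetrahydronaphthalene | COC[C@H]1Cc2cc(OC)c(OC)cc2[C@H](c2ccc(OC)c(OC)c2)[C@@H]1COC | target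

**Step count and risks**
Total steps: 6. Longest linear sequence: 6 (1 → 2 → 3 → 8 → 11 → 12 → 13; lactone 4 enters at step 3).

The three steps most likely to fail:

Step 4 (the proposed new cascade). The risks are:
- cyclopropane opening at the substituted ring carbon instead of the CH2;
- participation of the silyl ether oxygen at the cation;
- acid-induced dimerisation of 9;
- ring methoxymethylation of the electron-rich arenes;
- ionisation of the allylic ether in 10.

The fallback uses known chemistry only, sets out from 8 and rejoins at 11. The ring enlargement is run alone (TfOH 10 mol%, 4 Å MS, CH2Cl2) and 9 is isolated. Bromination–dehydrobromination of this 1,1-diarylalkene (pyridinium tribromide, CH2Cl2, −78 °C, then Et3N) gives the vinyl bromide tert-butyl{[(2R)-3-bromo-4-(3,4-dimethoxyphenyl)-6,7-dimethoxy-1,2-dihydronaphthalen-2-yl]methoxy}diphenylsilane F1. Bromine–lithium exchange (t-BuLi, THF, −78 °C) and C-alkylation of the vinyllithium with MeOCH2Cl gives 10, and Bu4NF then gives 11.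

Step 5 (directed hydrogenation). The risks are:
- the tetrasubstituted, aryl-flanked alkene may react slowly;
- the acidic iridium hydride may ionise the allylic methyl ether;
- the alkene may isomerise toward C2 and erode the stereocenter.

The fallback sets out from 11 and rejoins at 13, and replaces substrate direction by catalyst control. The alcohol is methylated first (NaH, MeI) to (2S)-4-(3,4-dimethoxyphenyl)-6,7-dimethoxy-2,3-bis(methoxymethyl)-1,2-dihydronaphthalene F2. F2 is then hydrogenated with a chiral phosphinooxazoline complex of iridium, [Ir(cod)(tBu-PHOX)][B(C6H3(CF3)2)4] (H2 50–100 bar, CH2Cl2). Both catalyst enantiomers are tested and the matched one, which adds H2 to the face syn to the C2 arm, is used; this gives 13 directly.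

Step 3 (double addition with in-situ silylation). The risks are:
- the sequence may stall at ketone 6;
- silylation may be incomplete or unselective;
- carbinol 8 is acid-labile on work-up.

The fallback sets out from 4 and rejoins at 8. Aminolysis of 4 with MeNH(OMe)·HCl and AlMe3 (CH2Cl2, 0 °C) gives the hydroxy Weinreb amide (1R,2S)-2-(hydroxymethyl)-N-methoxy-N-methylcyclopropane-1-carboxamide F3. Silylation (t-BuPh2SiCl, imidazole, DMF) gives (1R,2S)-2-{[(tert-butyldiphenylsilyl)oxy]methyl}-N-methoxy-N-methylcyclopropane-1-carboxamide F4. One equivalent of 5 (THF, −78 °C) gives the isolable ketone [(1R,2S)-2-{[(tert-butyldiphenylsilyl)oxy]methyl}cyclopropyl](3,4-dimethoxyphenyl)methanone F5, and a second, separate addition of 5 gives 8.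

**Further compounds**
F1 | step 4 | tert-butyl{[(2R)-3-bromo-4-(3,4-dimethoxyphenyl)-6,7-dimethoxy-1,2-dihydronaphthalen-2-yl]methoxy}diphenylsilane | CC(C)(C)[Si](c1ccccc1)(c1ccccc1)OC[C@H]1Cc2cc(OC)c(OC)cc2C(c2ccc(OC)c(OC)c2)=C1Br
F2 | step 5 | (2S)-4-(3,4-dimethoxyphenyl)-6,7-dimethoxy-2,3-bis(methoxymethyl)-1,2-dihydronaphthalene | COC[C@H]1Cc2cc(OC)c(OC)cc2C(c2ccc(OC)c(OC)c2)=C1COC
F3 | step 3 | (1R,2S)-2-(hydroxymethyl)-N-methoxy-N-methylcyclopropane-1-carboxamide | OC[C@H]1C[C@H]1C(=O)N(C)OC
F4 | step 3 | (1R,2S)-2-{[(tert-butyldiphenylsilyl)oxy]methyl}-N-methoxy-N-methylcyclopropane-1-carboxamide | CC(C)(C)[Si](c1ccccc1)(c1ccccc1)OC[C@H]1C[C@H]1C(=O)N(C)OC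
F5 | step 3 | [(1R,2S)-2-{[(tert-butyldiphenylsilyl)oxy]methyl}cyclopropyl](3,4-dimethoxyphenyl)methanone | CC(C)(C)[Si](c1ccccc1)(c1ccccc1)OC[C@H]1C[C@H]1C(=O)c1ccc(OC)c(OC)c1
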